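Take 0.217 as the number for these flasks: the rate constant of L's loss over that of its making, the selectivity factor, read below from one midnight reading.

| flask | X | G | Q | remark | time |
|---|---|---|---|---|---|
| autumn | 0.28 M | 0.34 M | 0.56 M | run made earlier |  |
| midnight | 0.28 M | 1.1 M | 0.56 M | run made earlier |  |
| violet | 0.28 M | 0.280 M | 0.560 M |  | 1.5 h |
| blue | 0.28 M | 0.700 M | 0.560 M |  | 1.5 h |
| green | 0.28 M | 0.840 M | 0.560 M |  | 1.5 h |

| run | time / min | L / % | X / % |
|---|---|---|---|
| autumn | 4.00 | 11 | 87 |
| autumn | 12.0 | 31 | 70 |
| autumn | 20.0 | 39 | 58 |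
| autumn | 30.0 | 48 | 45 |
| autumn | 50.0 | 55 | 36 |
| autumn | 60.0 | 59 | 37 |
| midnight | 4.00 | 37 | 63 |
| midnight | 12.0 | 60 | 28 |
| midnight | 20.0 | 64 | 15 |
| midnight | 30.0 | 62 | 5 |
| midnight | 50.0 | 51 | 0 |
| midnight | 60.0 | 48 | 0 |

(each reading ± 2 percentage points)

- a reading or a percentage of Q counts all its forms, free or not

- final L, as a percentage of the X charged, for each flask in turn (violet, blue, green)

Assume X + G gives L and L + G loses it. Each step takes one G, so G cancels from the ratio of the two rates, which is s·cL/cX. Call f the fraction of X left, and define lost L as 1 − f − L. The large term is 1 − f. Compute only the correction. While lost L is small, put cL/cX ≈ (1 − f)/f and add up: lost L = s·(ln(1/f) − 1 + f). At 12.0 min, midnight shows a lost L of 12.0% at f = 28%, and that gives s. Test it on autumn at 50.0 min. The rule gives 8.28%, and the readings give 9.00%, each reading scattering by 2 percentage points.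

Now bracket violet at 1.5 h. Autumn's X stood at 36% and 37% in its last readings. Violet has less G but runs longer. Take the first reading as my estimate of f at the high-conversion end, so L comes to about 55.7%. This is an estimate, not a strict limit. For the low end, shrink autumn's conversion in proportion to the G charged. Then f is 47.3% and L is 47.9%. For the final L of blue and green, I take the midnight peak reading, 64%, as a rough high mark and set no low end.

The forecast says 51%, 61% and 56%, and adds: “This is rough, since the simple model doesn't fit both runs cleanly.” Its violet value lies inside my bracket. Its blue value stands below the high mark.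

The flasks give 56.1%, 57.3% and 49.4%. Violet lands just above the top of my bracket, and blue stands below the high mark.

    X + G → Q + L (k = 0.00190 L mol⁻¹ s⁻¹)
    L + G → Q + D (k = 4.30 × 10⁻⁴ L mol⁻¹ s⁻¹)
    G ⇌ Z (K = 0.550, k = 2.00 × 10⁻⁴ s⁻¹)
    J ⇌ Q, rate k4*(cs4 - [Q]) while solid is left; crystals form when [Q] > cs4 (solubility = 0.150 M, k = 0.00690 s⁻¹)
    G → E (k = 6.20 × 10⁻⁷ s⁻¹)

In violet, both steps ran while G fell to 15.3% of its charge. At 1.50 h, L was still made 2.83 times faster than used up, X stood at 35.9%, and the rule with that f gives 8.32% against D of 7.99%. In blue, X fell to 12.9% by 0.750 h, where the rule gives 25.5% against D of 22.5%. L then dropped from 64.6% to 57.3%, with G at 28.4% of its charge at the end, and D ended at 38.6%.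

(The readings were generated by integration for an exercise.)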